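**Retrosynthetic overview**
- Feature: the plan rests on the central catechol, ring B of the flavone half. C3'(OH) and C4'(OH) are neighbours. C1' (bonded to flavone C2) and C6' (bonded to flavanone C6) are neighbours on the opposite edge, and only C2'–H and C5'–H lie between. C2'–C3'–C4'–C5' therefore maps onto a 2,3-dioxygenated buta-1,3-diene and C1'–C6' onto a disubstituted alkyne.
- Disconnection 1 (behind the global deprotection): [4+2] cycloaddition and dehydrogenation of a flavanon-6-yl–C≡C–chromon-2-yl alkyne with 2,3-bis(trimethylsilyloxy)buta-1,3-diene. The crowded C6–C6' aryl–aryl bond is laid down beforehand as an aryl–alkynyl bond.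
- Disconnection 2: the flavanone C6–C(sp) bond, by amine-free Sonogashira coupling of a (2R)-6-iodoflavanone with a 2-ethynylchromone.
- Disconnection 3: the flavanone C2–aryl bond, by rhodium-catalysed asymmetric conjugate arylation of a 6-iodochromone. The iodine position is fixed by the symmetry of 4-iodo-3,5-bis(MOM-oxy)phenol. Both pyranone rings are closed from o-hydroxyaryl ynones.
- Ring order: the pyranone of the flavanone half and the pyranone of the flavone half in parallel, then the central benzene ring last.

Key step: step 13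

Assumption: the sense of induction in step 6 is assigned from the quadrant model of atropisomeric diphosphine–rhodium catalysts, (R)-ligand giving the (2R)-flavanone; if the correlation is reversed for this chromone, the (S)-ligand is used and nothing else changes.
Assumption: the target string carries no descriptor for the tri-ortho-substituted C6–C6' axis, so this axis is treated as not configurationally defined and slowly interconverting rotamers of protected intermediates are carried on together.

Step 1
Reactants: 1 2-iodoresorcinol (2-iodobenzene-1,3-diol)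
Product: 2 2-iodo-1,3-bis(methoxymethoxy)benzene
Conditions: MOMCl (2.5 equiv), i-Pr2NEt (3 equiv), CH2Cl2, 0 °C to rt
Reagents that add atoms: chloromethyl methyl ether, COCCl
Why: Base-mediated O-alkylation (MOM ether formation) of both phenols should be clean, and the two acetals shield C4 and C6 while tolerating every basic, organometallic and thermal step before the final acid treatment.

Step 2
Reactants: 2 2-iodo-1,3-bis(methoxymethoxy)benzene
Product: 4 4-iodo-3,5-bis(methoxymethoxy)phenol, via pinacol arylboronate 3 (not isolated)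
Conditions: [Ir(OMe)(cod)]2 (1.5 mol%), 4,4'-di-tert-butyl-2,2'-bipyridine (3 mol%), B2pin2 (0.6 equiv), THF, 70 °C; then 30% aq H2O2, NaOH (1 equiv), 0 °C
Reagents that add atoms: bis(pinacolato)diboron, CC1(C)OB(B2OC(C)(C)C(C)(C)O2)OC1(C)C (boryl group of 3); hydrogen peroxide, OO (phenol oxygen of 4)
Why: Sterically governed iridium-catalysed aromatic C–H borylation should reach only C5, the one C–H bond without an ortho substituent, spares the C–I bond, and the one-pot peroxide oxidation of the boronate places the free OH para to iodine in a ring that is symmetric about its C1–C4 axis.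

Step 3
Reactants: 4 4-iodo-3,5-bis(methoxymethoxy)phenol
Product: 5 2-hydroxy-5-iodo-4,6-bis(methoxymethoxy)benzaldehyde
Conditions: MgCl2 (2 equiv), Et3N (4 equiv), (CH2O)n (6 equiv), MeCN, 80 °C; aq citric acid work-up
Reagents that add atoms: paraformaldehyde (reacts as formaldehyde), C=O
Why: Casnati–Skattebøl ortho-formylation through the magnesium phenoxide delivers the formyl group only next to the free OH, and since both ortho sites are equivalent and the para site carries iodine a single aldehyde should result, which locks iodine at the future C6.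

Step 4
Reactants: 5 2-hydroxy-5-iodo-4,6-bis(methoxymethoxy)benzaldehyde
Product: 6 racemic 1-[2-hydroxy-5-iodo-4,6-bis(methoxymethoxy)phenyl]prop-2-yn-1-ol
Conditions: HC≡CMgBr (0.5 M in THF, 3 equiv), THF, 0 °C to rt; aq NH4Cl
Reagents that add atoms: ethynylmagnesium bromide, C#C[Mg]Br
Why: Grignard 1,2-addition of the small acetylide to the aldehyde follows deprotonation of the phenol by the first equivalent, the stabilised acetylide does not undergo iodine–magnesium exchange, and the racemic carbinol centre is erased in step 5.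

Step 5
Reactants: 6 racemic 1-[2-hydroxy-5-iodo-4,6-bis(methoxymethoxy)phenyl]prop-2-yn-1-ol
Product: 8 6-iodo-5,7-bis(methoxymethoxy)-4H-chromen-4-one, via terminal ynone 7 (not isolated)
Conditions: activated MnO2 (15 equiv), CH2Cl2, rt; filter through Celite; DMAP (20 mol%), CH2Cl2–DMF, rt
Reagents that add atoms: none
Why: MnO2 oxidation of the benzylic–propargylic alcohol gives an o-alkynoylphenol that should close by the known DMAP-catalysed 6-endo-dig oxa-Michael cyclisation, both operations being neutral enough for the MOM ethers and the aryl iodide.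

Step 6
Reactants: 8 6-iodo-5,7-bis(methoxymethoxy)-4H-chromen-4-one; 9 4-(methoxymethoxy)phenylboronic acid
Product: 10 (2R)-6-iodo-5,7-bis(methoxymethoxy)-2-[4-(methoxymethoxy)phenyl]chroman-4-one
Conditions: [RhCl(C2H4)2]2 (1.5 mol%), (R)-2,2'-bis[bis(3,4,5-trifluorophenyl)phosphino]-6,6'-dimethoxy-1,1'-biphenyl (3.3 mol%), aq KOH (10 mol%), 9 (2.5 equiv), CH2Cl2–H2O 10:1, 25 °C
Reagents that add atoms: none
Why: Hayashi–Miyaura asymmetric 1,4-addition to a chromone, in which the aryl–rhodium species held by the (R)-biaryl diphosphine carbometalates one face of C2=C3 and so sets C2 as R, while the electron-poor ligand permits room temperature so that 1,2-addition, ring opening of the product and insertion into the hindered C–I bond should not compete.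

Step 7
Reactants: 11 2,4,6-trihydroxybenzaldehyde
Product: 12 2-hydroxy-4,6-bis(methoxymethoxy)benzaldehyde
Conditions: MOMCl (2.1 equiv), i-Pr2NEt (2.5 equiv), CH2Cl2, 0 °C
Reagents that add atoms: chloromethyl methyl ether, COCCl
Why: Selective MOM ether formation stops at the bis-ether because the last phenol is held in a hydrogen bond to the formyl oxygen and is far less nucleophilic under amine-base conditions.

Step 8
Reactants: 12 2-hydroxy-4,6-bis(methoxymethoxy)benzaldehyde; 13 1,4-bis(trimethylsilyl)buta-1,3-diyne
Product: 15 racemic 1-[2-hydroxy-4,6-bis(methoxymethoxy)phenyl]-5-(trimethylsilyl)penta-2,4-diyn-1-ol, via lithium (trimethylsilyl)butadiynide 14 (not isolated)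
Conditions: 13 (1.3 equiv), MeLi·LiBr (1.25 equiv), THF, 0 °C to rt; then 12 pre-treated with LiN(SiMe3)2 (1.0 equiv), THF, −78 to 0 °C; aq NH4Cl
Reagents that add atoms: none
Why: Mono-desilylative lithiation of the bis(silyl)diyne followed by alkynyllithium 1,2-addition to the aldehyde, whose phenol is masked as its lithium salt, installs all four carbons of chromone C3, C2 and the future alkyne at once, and the racemic carbinol centre disappears in step 9.

Step 9
Reactants: 15 racemic 1-[2-hydroxy-4,6-bis(methoxymethoxy)phenyl]-5-(trimethylsilyl)penta-2,4-diyn-1-ol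
Product: 17 5,7-bis(methoxymethoxy)-2-[(trimethylsilyl)ethynyl]-4H-chromen-4-one, via silylated diynone 16 (not isolated)
Conditions: activated MnO2 (15 equiv), CH2Cl2, rt; filter through Celite; DMAP (20 mol%), CH2Cl2–DMF, rt
Reagents that add atoms: none
Why: MnO2 oxidation and DMAP-catalysed 6-endo-dig oxa-Michael cyclisation of the o-alkynoylphenol, in which the phenol can reach only the β-carbon of the inner triple bond to make a six-membered ring, so that the outer silylalkyne is left as the C2 substituent.

Step 10
Reactants: 17 5,7-bis(methoxymethoxy)-2-[(trimethylsilyl)ethynyl]-4H-chromen-4-one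
Product: 18 2-ethynyl-5,7-bis(methoxymethoxy)-4H-chromen-4-one
Conditions: n-Bu4NF (1.1 equiv), AcOH (1.2 equiv), THF, −20 to 0 °C
Reagents that add atoms: none
Why: Fluoride-induced protodesilylation of an acceptor-substituted alkynylsilane is very fast, and the acetic acid buffer keeps free acetylide and basic fluoride from adding to the activated alkyne or opening the pyranone.

Step 11
Reactants: 19 2,3-butanedione
Product: 20 2,3-bis(trimethylsilyloxy)buta-1,3-diene
Conditions: TMSOTf (2.2 equiv), Et3N (2.6 equiv), Et2O, 0 °C to rt; distillation under reduced pressure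
Reagents that add atoms: trimethylsilyl trifluoromethanesulfonate, C[Si](C)(C)OS(=O)(=O)C(F)(F)F
Why: Double soft enolisation and O-silylation of the 1,2-diketone (silyl enol ether formation with a silyl triflate and a tertiary amine) is the standard access to this symmetric diene, which is purified by distillation and stored over no acid.

Step 12
Reactants: 10 (2R)-6-iodo-5,7-bis(methoxymethoxy)-2-[4-(methoxymethoxy)phenyl]chroman-4-one; 18 2-ethynyl-5,7-bis(methoxymethoxy)-4H-chromen-4-one
Product: 21 (2R)-6-{[5,7-bis(methoxymethoxy)-4-oxo-4H-chromen-2-yl]ethynyl}-5,7-bis(methoxymethoxy)-2-[4-(methoxymethoxy)phenyl]chroman-4-one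
Conditions: PdCl2(PPh3)2 (5 mol%), CuI (10 mol%), powdered anhydrous K2CO3 (1.5 equiv), THF, 40 °C, Ar; 18 (1.3 equiv) added over 4 h
Reagents that add atoms: none
Why: Sonogashira coupling in the amine-free carbonate variant used for acceptor alkynes such as propiolates, where the insoluble base only has to deprotonate the acidic copper-bound alkyne, the iodide allows a low temperature, and no amine is present to add to the alkyne, open the pyranone or epimerise C2 by retro-oxa-Michael opening.

Step 13
Reactants: 21 (2R)-6-{[5,7-bis(methoxymethoxy)-4-oxo-4H-chromen-2-yl]ethynyl}-5,7-bis(methoxymethoxy)-2-[4-(methoxymethoxy)phenyl]chroman-4-one; 20 2,3-bis(trimethylsilyloxy)buta-1,3-diene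
Product: 23 (2R)-6-{2-[5,7-bis(methoxymethoxy)-4-oxo-4H-chromen-2-yl]-4,5-bis(trimethylsilyloxy)phenyl}-5,7-bis(methoxymethoxy)-2-[4-(methoxymethoxy)phenyl]chroman-4-one, via cyclohexa-1,4-diene adduct 22 (not isolated)
Conditions: 20 (10 equiv), BHT (5 mol%), mesitylene (1 M in 21), silylated sealed tube, 160 °C; cool, strip excess 20 in vacuo; same flask, DDQ (1.05 equiv), toluene, 0 °C; filter, concentrate, use crude
Reagents that add atoms: none
Why: Proposed new method: both CH2 ends of diene 20, whose HOMO is raised by the two silyloxy groups, bond in one thermally allowed [4πs+2πs] event to the two sp carbons of 21, which act as the far end of a vinylogous ynone because the triple bond is conjugated with the pyranone enone (C2=C3–C4=O), and adduct 22 then gives up hydride and a proton from its two doubly allylic CH2 groups to DDQ so that the benzene ring appears with both O–Si bonds in place. The closest known reactions are the cycloadditions of 2,3-bis(silyloxy)butadienes with acetylenic esters and ketones followed by dehydrogenation to catechol ethers, and the cycloadditions of 2-styrylchromones at their exocyclic π bond with reactive dienes followed by aromatisation, but a 2-(arylethynyl)chromone carrying a di-ortho-alkoxyaryl group has not served as the 2π partner. The one new ring, the six-membered carbocycle C1'–C6', closes by intermolecular [4+2] annulation in which the bonds C1'–C2' and C6'–C5' form together. No stereocentre is created, the symmetric diene removes any regiochemical question, and flavanone C2 is a spectator protected by the absence of acid and base. The cycloaddition must choose the alkyne over the only other electron-poor C=C bond, chromone C2=C3 (the flavanone ring is saturated at that position), and this is secured because that bond is trisubstituted and embedded in the cross-conjugated pyranone, whereas the linear alkyne has to accommodate only two small methylene termini. The oxidation must choose 22 over the flavanone C2–H/C3–H pair and over any liberated catechol, which is secured by removing the excess enol ether first, limiting DDQ to one equivalent and working at 0 °C.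

Step 14
Reactants: 23 (2R)-6-{2-[5,7-bis(methoxymethoxy)-4-oxo-4H-chromen-2-yl]-4,5-bis(trimethylsilyloxy)phenyl}-5,7-bis(methoxymethoxy)-2-[4-(methoxymethoxy)phenyl]chroman-4-one
Product: 24 (2R)-6-[2-(5,7-dihydroxy-4-oxo-4H-chromen-2-yl)-4,5-dihydroxyphenyl]-5,7-dihydroxy-2-(4-hydroxyphenyl)chroman-4-one (target)
Conditions: HCl (1.25 M in MeOH), THF, 0 to 40 °C; work-up below pH 6; reversed-phase chromatography with 0.1% HCO2H
Reagents that add atoms: none
Why: Acid-catalysed acetal exchange of the five MOM ethers and methanolysis of the two aryl silyl ethers occur together, and because racemisation of a flavanone runs through enolate or phenoxide-driven ring opening the stereocentre should hold in a medium that stays acidic and only mildly warm.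

**Compound list**
1 | 2-iodoresorcinol | Oc1cccc(O)c1I | starting material
2 | 2-iodo-1,3-bis(methoxymethoxy)benzene | COCOc1cccc(OCOC)c1I | intermediate
3 | 2-[4-iodo-3,5-bis(methoxymethoxy)phenyl]-4,4,5,5-tetramethyl-1,3,2-dioxaborolane | COCOc1cc(B2OC(C)(C)C(C)(C)O2)cc(OCOC)c1I | intermediate
4 | 4-iodo-3,5-bis(methoxymethoxy)phenol | COCOc1cc(O)cc(OCOC)c1I | intermediate
5 | 2-hydroxy-5-iodo-4,6-bis(methoxymethoxy)benzaldehyde | O=Cc1c(O)cc(OCOC)c(I)c1OCOC | intermediate
6 | racemic 1-[2-hydroxy-5-iodo-4,6-bis(methoxymethoxy)phenyl]prop-2-yn-1-ol | C#CC(O)c1c(O)cc(OCOC)c(I)c1OCOC | intermediate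
7 | 1-[2-hydroxy-5-iodo-4,6-bis(methoxymethoxy)phenyl]prop-2-yn-1-one | C#CC(=O)c1c(O)cc(OCOC)c(I)c1OCOC | intermediate
8 | 6-iodo-5,7-bis(methoxymethoxy)-4H-chromen-4-one | O=c1ccoc2cc(OCOC)c(I)c(OCOC)c12 | intermediate
9 | 4-(methoxymethoxy)phenylboronic acid | COCOc1ccc(B(O)O)cc1 | starting material
10 | (2R)-6-iodo-5,7-bis(methoxymethoxy)-2-[4-(methoxymethoxy)phenyl]chroman-4-one | O=C1C[C@H](c2ccc(OCOC)cc2)Oc2cc(OCOC)c(I)c(OCOC)c21 | intermediate
11 | 2,4,6-trihydroxybenzaldehyde | O=Cc1c(O)cc(O)cc1O | starting material
12 | 2-hydroxy-4,6-bis(methoxymethoxy)benzaldehyde | O=Cc1c(O)cc(OCOC)cc1OCOC | intermediate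
13 | 1,4-bis(trimethylsilyl)buta-1,3-diyne | C[Si](C)(C)C#CC#C[Si](C)(C)C | starting material
14 | lithium (trimethylsilyl)butadiynide | [Li]C#CC#C[Si](C)(C)C | intermediate
15 | racemic 1-[2-hydroxy-4,6-bis(methoxymethoxy)phenyl]-5-(trimethylsilyl)penta-2,4-diyn-1-ol | C[Si](C)(C)C#CC#CC(O)c1c(O)cc(OCOC)cc1OCOC | intermediate
16 | 1-[2-hydroxy-4,6-bis(methoxymethoxy)phenyl]-5-(trimethylsilyl)penta-2,4-diyn-1-one | C[Si](C)(C)C#CC#CC(=O)c1c(O)cc(OCOC)cc1OCOC | intermediate
17 | 5,7-bis(methoxymethoxy)-2-[(trimethylsilyl)ethynyl]-4H-chromen-4-one | C[Si](C)(C)C#Cc1cc(=O)c2c(OCOC)cc(OCOC)cc2o1 | intermediate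
18 | 2-ethynyl-5,7-bis(methoxymethoxy)-4H-chromen-4-one | C#Cc1cc(=O)c2c(OCOC)cc(OCOC)cc2o1 | intermediate
19 | 2,3-butanedione | CC(=O)C(C)=O | starting material
20 | 2,3-bis(trimethylsilyloxy)buta-1,3-diene | C=C(O[Si](C)(C)C)C(=C)O[Si](C)(C)C | intermediate
21 | (2R)-6-(chromon-2-ylethynyl)flavanone penta-MOM ether (full name in step 12) | O=C1C[C@H](c2ccc(OCOC)cc2)Oc2cc(OCOC)c(C#Cc3cc(=O)c4c(OCOC)cc(OCOC)cc4o3)c(OCOC)c21 | intermediate
22 | (2R)-6-{2-[5,7-bis(methoxymethoxy)-4-oxo-4H-chromen-2-yl]-4,5-bis(trimethylsilyloxy)cyclohexa-1,4-dien-1-yl}-5,7-bis(methoxymethoxy)-2-[4-(methoxymethoxy)phenyl]chroman-4-one | O=C1C[C@H](c2ccc(OCOC)cc2)Oc2cc(OCOC)c(C3=C(c4cc(=O)c5c(OCOC)cc(OCOC)cc5o4)CC(O[Si](C)(C)C)=C(O[Si](C)(C)C)C3)c(OCOC)c21 | intermediate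
23 | (2R)-penta-MOM ether of the target with the catechol as bis(trimethylsilyl) ether (full name in step 13) | O=C1C[C@H](c2ccc(OCOC)cc2)Oc2cc(OCOC)c(-c3cc(O[Si](C)(C)C)c(O[Si](C)(C)C)cc3-c3cc(=O)c4c(OCOC)cc(OCOC)cc4o3)c(OCOC)c21 | intermediate
24 | (2R)-6-[2-(5,7-dihydroxy-4-oxo-4H-chromen-2-yl)-4,5-dihydroxyphenyl]-5,7-dihydroxy-2-(4-hydroxyphenyl)chroman-4-one | O=C1C[C@H](c2ccc(O)cc2)Oc2cc(O)c(-c3cc(O)c(O)cc3-c3cc(=O)c4c(O)cc(O)cc4o3)c(O)c21 | target

**Total step count:** 14
**Longest linear sequence:** 9 steps (steps 1–6, 12, 13, 14)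

**Steps most likely to fail**

1. **Step 13.**
   - What may go wrong: the cycloaddition may be too slow at temperatures the bis(silyloxy)diene tolerates. The triple bond is activated only vinylogously, receives electron density from a trioxygenated aryl group and is flanked by two ortho MOM ethers. The diene may be lost by desilylation or oligomerisation first. Long heating may erode C2 by thermal ring opening. DDQ may over-oxidise once a silyl group has fallen off.
   - Fallback: it sets out from 12 and 8 and comes back at 24. The central ring is bought instead of built, and the hindered biaryl bond is made by cross-coupling before any stereocentre exists.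
   - Commercial 2-bromo-4,5-dihydroxybenzaldehyde is protected (MOMCl, i-Pr2NEt) to 2-bromo-4,5-bis(methoxymethoxy)benzaldehyde F1.
   - F1 is homologated with the Ohira–Bestmann reagent (K2CO3, MeOH) to 1-bromo-2-ethynyl-4,5-bis(methoxymethoxy)benzene F2.
   - EtMgBr converts F2 into the arylethynylmagnesium bromide F3, which adds to 12 to give the propargylic alcohol F4.
   - MnO2 gives the o-hydroxyaryl ynone F5, and DMAP closes it to the 6'-bromoflavone tetra-MOM ether F6.
   - Miyaura borylation (PdCl2(dppf), B2pin2, KOAc, dioxane, 90 °C) gives the flavone 6'-boronate F7.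
   - Suzuki–Miyaura coupling of F7 with 8 (Pd(OAc)2, SPhos, K3PO4, toluene–H2O, 80 °C) gives the chromone–flavone biaryl hexa-MOM ether F8.
   - Arylation with 9 under the conditions of step 6 should touch only the 2-unsubstituted chromone, since a 2-arylchromone would have to form a quaternary centre. It gives the (2R)-hepta-MOM ether F9.
   - The conditions of step 14 convert F9 into 24.

2. **Step 12.**
   - What may go wrong: slow oxidative addition and transmetalation at the doubly ortho-substituted, electron-rich iodide may let oxidative dimerisation or oligomerisation of the acceptor alkyne take over. Prolonged contact with carbonate may erode the enantiomeric purity through reversible retro-oxa-Michael ring opening.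
   - Fallback: it sets out from 17 and 10 and comes back at 21. The base is removed altogether by using a preformed organometallic.
   - Silicon–tin exchange on 17 ((Bu3Sn)2O, 0.55 equiv, n-Bu4NF 2 mol%, THF, 60 °C) gives the 2-[(tributylstannyl)ethynyl]chromone F10, which is used crude.
   - Neutral Stille alkynylation of 10 with F10 (Pd2(dba)3, AsPh3, CuI 10 mol%, toluene, 70 °C) gives 21.

3. **Step 6.**
   - What may go wrong: the 5,7-dioxygenation lowers the electrophilicity of C2, so conversion may stall while the boronic acid is consumed by protodeboronation. The peri 5-OMOM group may lower the facial selectivity. Slow insertion of rhodium into the C–I bond may deactivate the catalyst.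
   - Fallback: it sets out from 5 and comes back at 10. The heterocycle is closed by oxa-Michael addition and the enantiomers are separated.
   - MeMgBr (3 equiv, THF, 0 °C) gives the benzylic alcohol F11, and MnO2 gives the 2-hydroxy-5-iodoacetophenone F12.
   - Claisen–Schmidt condensation with commercial 4-(methoxymethoxy)benzaldehyde (KOH, EtOH) gives the (E)-chalcone F13.
   - NaOAc in refluxing EtOH closes F13 to the racemic flavanone F14.
   - Preparative chromatography on a polysaccharide-based chiral stationary phase delivers 10 and the (2S)-enantiomer F15. F15 is re-equilibrated to F14 with NaOAc in EtOH and recycled.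

**Further compounds**
F1 | step 13 | 2-bromo-4,5-bis(methoxymethoxy)benzaldehyde | O=Cc1cc(OCOC)c(OCOC)cc1Br
F2 | step 13 | 1-bromo-2-ethynyl-4,5-bis(methoxymethoxy)benzene | C#Cc1cc(OCOC)c(OCOC)cc1Br
F3 | step 13 | [2-bromo-4,5-bis(methoxymethoxy)phenyl]ethynylmagnesium bromide | Br[Mg]C#Cc1cc(OCOC)c(OCOC)cc1Br
F4 | step 13 | racemic 3-[2-bromo-4,5-bis(methoxymethoxy)phenyl]-1-[2-hydroxy-4,6-bis(methoxymethoxy)phenyl]prop-2-yn-1-ol | OC(C#Cc1cc(OCOC)c(OCOC)cc1Br)c1c(O)cc(OCOC)cc1OCOC
F5 | step 13 | 3-[2-bromo-4,5-bis(methoxymethoxy)phenyl]-1-[2-hydroxy-4,6-bis(methoxymethoxy)phenyl]prop-2-yn-1-one | O=C(C#Cc1cc(OCOC)c(OCOC)cc1Br)c1c(O)cc(OCOC)cc1OCOC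
F6 | step 13 | 2-[2-bromo-4,5-bis(methoxymethoxy)phenyl]-5,7-bis(methoxymethoxy)-4H-chromen-4-one | O=c1cc(-c2cc(OCOC)c(OCOC)cc2Br)oc2cc(OCOC)cc(OCOC)c12
F7 | step 13 | 5,7-bis(methoxymethoxy)-2-[4,5-bis(methoxymethoxy)-2-(4,4,5,5-tetramethyl-1,3,2-dioxaborolan-2-yl)phenyl]-4H-chromen-4-one | O=c1cc(-c2cc(OCOC)c(OCOC)cc2B2OC(C)(C)C(C)(C)O2)oc2cc(OCOC)cc(OCOC)c12
F8 | step 13 | 6-{2-[5,7-bis(methoxymethoxy)-4-oxo-4H-chromen-2-yl]-4,5-bis(methoxymethoxy)phenyl}-5,7-bis(methoxymethoxy)-4H-chromen-4-one | O=c1ccoc2cc(OCOC)c(-c3cc(OCOC)c(OCOC)cc3-c3cc(=O)c4c(OCOC)cc(OCOC)cc4o3)c(OCOC)c12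
F9 | step 13 | (2R)-6-{2-[5,7-bis(methoxymethoxy)-4-oxo-4H-chromen-2-yl]-4,5-bis(methoxymethoxy)phenyl}-5,7-bis(methoxymethoxy)-2-[4-(methoxymethoxy)phenyl]chroman-4-one | O=C1C[C@H](c2ccc(OCOC)cc2)Oc2cc(OCOC)c(-c3cc(OCOC)c(OCOC)cc3-c3cc(=O)c4c(OCOC)cc(OCOC)cc4o3)c(OCOC)c21
F10 | step 12 | 5,7-bis(methoxymethoxy)-2-[(tributylstannyl)ethynyl]-4H-chromen-4-one | CCCC[Sn](CCCC)(CCCC)C#Cc1cc(=O)c2c(OCOC)cc(OCOC)cc2o1
F11 | step 6 | racemic 2-(1-hydroxyethyl)-4-iodo-3,5-bis(methoxymethoxy)phenol | CC(O)c1c(O)cc(OCOC)c(I)c1OCOC
F12 | step 6 | 1-[2-hydroxy-5-iodo-4,6-bis(methoxymethoxy)phenyl]ethan-1-one | CC(=O)c1c(O)cc(OCOC)c(I)c1OCOC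
F13 | step 6 | (E)-1-[2-hydroxy-5-iodo-4,6-bis(methoxymethoxy)phenyl]-3-[4-(methoxymethoxy)phenyl]prop-2-en-1-one | O=C(/C=C/c1ccc(OCOC)cc1)c1c(O)cc(OCOC)c(I)c1OCOC
F14 | step 6 | racemic 6-iodo-5,7-bis(methoxymethoxy)-2-[4-(methoxymethoxy)phenyl]chroman-4-one | O=C1CC(c2ccc(OCOC)cc2)Oc2cc(OCOC)c(I)c(OCOC)c21
F15 | step 6 | (2S)-6-iodo-5,7-bis(methoxymethoxy)-2-[4-(methoxymethoxy)phenyl]chroman-4-one | O=C1C[C@@H](c2ccc(OCOC)cc2)Oc2cc(OCOC)c(I)c(OCOC)c21
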